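(The earlier runs and the new flask stem from a simulated flask for substances that don't exist; scatter was added.)

**Same loss.** The spring run holds twice the catalyst of the dawn run, yet by 4.00 h its readings show 11.5 mM of substrate lost against 10.6 mM, so I treat the loss as a steady rate and expect dissolved gas well below saturation, without putting a number on it.

| flask | substrate | gas phase | catalyst | remark | time |
|---|---|---|---|---|---|
| dawn | 49 mM | 2.5 mM (held) | 0.80 mM | run made earlier |  |
| spring | 49 mM | 2.5 mM (held) | 1.8 mM | run made earlier |  |
| dusk | 74 mM | 2.5 mM (held) | 1.2 mM | run made earlier |  |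
| flask | 49 mM | 2.5 mM (held) | 1.2 mM |  | 5.0 h |

| run | time / h | target / % | substrate / % |
|---|---|---|---|
| dawn | 0.250 | 0 | 99.7 |
| dawn | 0.833 | 5.5 | 97.0 |
| dawn | 1.33 | 6.3 | 93.2 |
| dawn | 2.00 | 8.3 | 89.0 |
| dawn | 3.00 | 12.0 | 85.3 |
| dawn | 4.00 | 15.1 | 78.4 |
| spring | 0.333 | 0 | 97.5 |
| spring | 0.500 | 2.4 | 97.4 |
| spring | 0.833 | 6.9 | 96.2 |
| spring | 1.33 | 8.6 | 89.0 |
| spring | 2.50 | 11.6 | 85.2 |
| spring | 4.00 | 13.9 | 76.6 |
| dusk | 0.333 | 2.3 | 98.1 |
| dusk | 0.667 | 2.6 | 97.5 |
| dusk | 1.00 | 3.8 | 96.4 |
| dusk | 2.00 | 7.2 | 91.7 |
| dusk | 4.00 | 10.0 | 82.5 |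

(scatter of a reading: 1 percentage point)

- at the start none of the gas phase is in solution

1. amount of target at 5.0 h, in percent of the substrate charged
2. concentration of dissolved gas in solution at 5.0 h, in percent of saturation

**First chain.** Dawn and spring, with the flask's substrate and with catalyst below and above its charge, lose on average 2.76 mM h⁻¹, so I reckon that by 5.0 h the flask will have lost a fraction L = 28.1% and will keep x = 71.9%. Those runs turned 64.4% of lost substrate into target, which gives 18.1%.

**Weak link.** That fixed share is the weak link, since at the last dawn reading lost substrate exceeds target and I suspect target reacts on. Suppose substrate A falls at a·A and target P changes at a·(A − s·P), with a holding gas and catalyst. Dividing removes a, and integrating gives target y = (x − x^s)/(s − 1), or for small L, s ≈ 2(L − y)/L². The last readings give 2.79, 3.47 and 4.90, scattered readings averaging 3.72. This s, the selectivity factor, target's rate constant of loss over substrate's, gives me 15.7%.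

**The result.** The forecast says 17.5% of target, more than mine, and dissolved gas at 15% of saturation, holding that “the rate looks limited by gas transfer”. The flask gives 15.3% of target, with dissolved gas at 19.6% of saturation.

    dissolved gas + catalyst + target → catalyst + over-reaction product (k = 3.60 × 10⁵ M⁻² h⁻¹)
    gas phase ⇌ dissolved gas, rate k2*(csat - [dissolved gas]) (kL = 1.80 h⁻¹)
    substrate + dissolved gas + catalyst ⇌ catalyst + target (K = 3100 M⁻¹, k = 1.10 × 10⁵ M⁻² h⁻¹)

The flask keeps 74% of its substrate and holds 10.4% of over-reaction product, and that x in my curve gives 15.2%. A second flask, the same but charged with 200 mM of substrate, keeps 91% at 5.00 h, where the curve gives 7.57%, and it holds 7.59% of target.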